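Of the substrate charged on Sunday, 64.8% was left at 120 min, and the readings leave a gap of 10.5%, read here as double product. Each substrate lost on Sunday therefore cost 1.30 coupling partner. At 20.0 min the two runs stand alike, 92.2% and 92.3%, at equal partner but different substrate charges. The substrate's loss therefore reads as first order in substrate. With [coupling partner], which falls during a run, as the second factor, Sunday's early reading at charged partner gives a second-order constant of 0.00338 M⁻¹ min⁻¹.

| setting | Sunday's | Saturday's | flask |
|---|---|---|---|
| substrate | 0.75 M | 3 M | 1.5 M |
| coupling partner | 1.2 M | 1.2 M | 1.20 M |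
| remark | run made earlier | run made earlier |  |
| time |  |  | 2.5 h |

| run | time / min | substrate / % | single product / % | other mono adduct / % |
|---|---|---|---|---|
| Sunday's | 10.0 | 95.8 | 2.8 | 1.1 |
| Sunday's | 20.0 | 92.2 | 4.9 | 1.7 |
| Sunday's | 50.0 | 81.9 | 10.9 | 3.8 |
| Sunday's | 120 | 64.8 | 17.8 | 6.9 |
| Saturday's | 10.0 | 96.0 | 3.0 | 0.6 |
| Saturday's | 20.0 | 92.3 | 5.2 | 1.2 |
| Saturday's | 50.0 | 84.9 | 8.8 | 3.5 |
| Saturday's | 120 | 76.1 | 13.7 | 5.0 |

(scatter of a reading: 0.5 percentage points)

1. amount of substrate at 2.5 h, in percent of the substrate charged
2. amount of single product at 2.5 h, in percent of the substrate charged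
3. amount of other mono adduct at 2.5 h, in percent of the substrate charged
4. amount of double product at 2.5 h, in percent of the substrate charged



My ladder starts with the mono adducts: their mean stock over their drain on Sunday gives 141 min. Next comes the flask's own 2.5 h, then the partner's time constant at charged substrate, 197 min, and slowest the substrate's at charged partner, 246 min. The flask should therefore show mono adducts already being drained, with both charges still present.

Taking Sunday's leftover as a guess, the flask's partner ends near 42.9% of its charge. Averaging start and end gives 0.435 substrate turnovers, meaning k times the time integral of [coupling partner]. That leaves 64.7% substrate.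

The forecast gives 65.2%, 17.4%, 6.6% and 10.8%, on the ground that “The missing mass balance is double product”.

The flask gives 65.0%, 16.5%, 7.30% and 8.69%, each within the margin, and it also holds 2.51% isomer of the product.

    single product ⇌ isomer of the product (K = 0.300, k = 0.00214 min⁻¹)
    substrate + coupling partner → other mono adduct (k = 8.58 × 10⁻⁴ M⁻¹ min⁻¹)
    substrate + coupling partner → single product (k = 0.00262 M⁻¹ min⁻¹)
    coupling partner + single product → double product (k = 0.00565 M⁻¹ min⁻¹)
    coupling partner + other mono adduct → double product (k = 0.00260 M⁻¹ min⁻¹)

This flask is not at rest: its substrate shows 0.431 turnovers against 0.435 counted, with 45% of the partner left. At 25.0 h the partner stands at 0.131% and the substrate at 43.2%, twice the turnovers. Double product climbs to 23.1%, while single product moves to 18.2%.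

For the neighbour with 0.90 M substrate, the partner ends near 65.6%, giving 0.504 turnovers and 60.4% substrate. Computed, that neighbour holds 60.8% substrate and 62% partner.

All runs are calculated on assumed constants, noise included.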